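Ring B is read as a cyclohexene (labdane numbering): the oxygen-bearing C6–C7 carbons are the new double bond of a [4+2] adduct, and the C5–C10 and C8–C9 bonds are its two new σ bonds. An intramolecular Diels–Alder reaction of an acyclic (2E,8E,10Z)-trienal therefore closes rings A and B at once: C5=C6–C7(OSi)=C8 is the diene, the C9=C10 enal the dienophile and C1–C4 the tether. A chiral oxazaborolidinium catalyst sets C5, C9 and C10 (trans ring fusion, C20 methyl cis to the C9 branch). The resulting C6=C7 silyl enol ether is the handle for the C6, C7 and C8 oxygens. Side-chain diene and angelate are added late.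

Key step: step 7

Remark: labdane numbering is used throughout (C1–C10 decalin, C11–C16 side chain on C9, C17 on C8, C18/C19 on C4, C20 on C10; β = face of the C20 methyl); C8 of ketones 13–17 is epimerisable, is drawn as formed in step 7 and is reset in step 12.

Step 1
Reactants: 1 ethyl acetoacetate
Product: 2 ethyl (E)-3-(trifluoromethylsulfonyloxy)but-2-enoate
Conditions: Tf2O, aq. Me4NOH, hexane, 5 °C → rt
Reagents that add atoms: triflic anhydride, O=S(=O)(OS(=O)(=O)C(F)(F)F)C(F)(F)F
Why: O-triflation of the non-chelated tetramethylammonium enolate of the β-keto ester should give the (E)-enol triflate (OTf trans to the ester), the geometry that becomes the (E)-trisubstituted C9=C10 dienophile.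

Step 2
Reactants: 3 2,2-dimethylpent-4-enal; 4 diethyl (2-oxobutyl)phosphonate
Product: 5 (E)-6,6-dimethylnona-4,8-dien-3-one
Conditions: Ba(OH)2·8H2O, wet THF, rt
Reagents that add atoms: none
Why: Horner–Wadsworth–Emmons olefination of a non-enolisable α-quaternary aldehyde with a β-ketophosphonate should give the (E)-enone (future C5=C6).

Step 3
Reactants: 5 (E)-6,6-dimethylnona-4,8-dien-3-one
Product: 6 (2Z,4E)-6,6-dimethyl-3-(triisopropylsilyloxy)nona-2,4,8-triene
Conditions: TIPSOTf, Et3N, CH2Cl2, 0 °C → rt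
Reagents that add atoms: triisopropylsilyl triflate, CC(C)[Si](OS(=O)(=O)C(F)(F)F)(C(C)C)C(C)C
Why: Soft enolisation of the ethyl ketone (the only enolisable side, C4 being quaternary) should give the 2-silyloxy diene with the thermodynamically preferred (Z)-enol ether, which places the C17 methyl on the outside of the diene.

Step 4
Reactants: 6 (2Z,4E)-6,6-dimethyl-3-(triisopropylsilyloxy)nona-2,4,8-triene; 2 ethyl (E)-3-(trifluoromethylsulfonyloxy)but-2-enoate
Product: 8 ethyl (2E,8E,10Z)-3,7,7-trimethyl-10-(triisopropylsilyloxy)dodeca-2,8,10-trienoate, via B-alkyl-9-BBN adduct 7 (not isolated)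
Conditions: 9-BBN, THF, 0 °C → rt; then 2, PdCl2(dppf) (5 mol%), aq. K3PO4, DMF, rt → 50 °C
Reagents that add atoms: none
Why: 9-BBN hydroborates the monosubstituted terminal alkene much faster than the disubstituted and enol-ether alkenes, and the B-alkyl Suzuki–Miyaura coupling with the enol triflate proceeds with retention, which fixes the (E)-geometry of C9=C10.

Step 5
Reactants: 8 ethyl (2E,8E,10Z)-3,7,7-trimethyl-10-(triisopropylsilyloxy)dodeca-2,8,10-trienoate
Product: 9 (2E,8E,10Z)-3,7,7-trimethyl-10-(triisopropylsilyloxy)dodeca-2,8,10-trien-1-ol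
Conditions: DIBAL-H, CH2Cl2, −78 °C; Rochelle salt work-up
Reagents that add atoms: none
Why: DIBAL-H reduces the enoate 1,2 to the allylic alcohol at low temperature and leaves the silyl dienol ether untouched.

Step 6
Reactants: 9 (2E,8E,10Z)-3,7,7-trimethyl-10-(triisopropylsilyloxy)dodeca-2,8,10-trien-1-ol
Product: 10 (2E,8E,10Z)-3,7,7-trimethyl-10-(triisopropylsilyloxy)dodeca-2,8,10-trienal
Conditions: MnO2, CH2Cl2, rt
Reagents that add atoms: none
Why: MnO2 oxidises the allylic alcohol selectively to the enal under neutral heterogeneous conditions that should tolerate the silyl dienol ether and not scramble the alkene geometry.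

Step 7
Reactants: 10 (2E,8E,10Z)-3,7,7-trimethyl-10-(triisopropylsilyloxy)dodeca-2,8,10-trienal
Product: 11 7-(triisopropylsilyloxy)-12,13,14,15,16-pentanorlabd-6-en-11-al (trans-fused; 5α-H, 8β-CH3, 9β-CHO, 10β-CH3)
Conditions: (R)-3,3-diphenyl-1-(o-tolyl)tetrahydropyrrolo[1,2-c][1,3,2]oxazaborole (20 mol%), Tf2NH (18 mol%), CH2Cl2 (0.02 M), −78 → −40 °C
Reagents that add atoms: none
Why: The cationic oxazaborolidine lowers the enal LUMO and should trigger a concerted, asynchronous intramolecular [4+2] cycloaddition (type 1 intramolecular Diels–Alder reaction of a 1,3,9-decatriene); the closest known reaction type is the oxazaborolidinium-catalysed enantioselective Diels–Alder reaction of enals, which includes trienal cyclisations and reactions of 2-silyloxy dienes. Ring B closes as the six-membered cycloaddition ring (C5–C10 and C8–C9 formed suprafacially on both components), and ring A closes in the same event as the six-membered ring spanned by the C1–C4 tether between C10 and C5. C9 and C10 follow stereospecifically from the (E)-dienophile (C20 methyl cis to the formyl group); C5 follows from the endo transition state (formyl under the diene, tether anti), which the Lewis acid favours and which gives the trans ring fusion; C8 follows from the (Z)-enol ether (methyl outside, 8β-CH3) and is erased later. The absolute configuration is set by the catalyst: by the formyl C–H···O binding model the (R)-catalyst holds the s-trans enal over a catalyst phenyl ring and should leave the C9 Si/C10 Re face open. The step needs endo over exo selectivity and survival of the enol ether; regiochemistry is secured by the four-carbon tether, which allows only the C5–C10/C8–C9 pairing, and the bulky triisopropylsilyl group protects the enol ether from the acidic catalyst.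

Step 8
Reactants: 11 7-(triisopropylsilyloxy)-12,13,14,15,16-pentanorlabd-6-en-11-al
Product: 13 7-oxo-6α-(triisopropylsilyloxy)-12,13,14,15,16-pentanorlabdan-11-al, via silyloxy epoxide 12 (not isolated)
Conditions: mCPBA, hexane/CH2Cl2, −20 °C → rt
Reagents that add atoms: mCPBA, OOC(=O)c1cccc(Cl)c1
Why: Rubottom oxidation, in which the peracid epoxidises the electron-rich C6=C7 enol ether (much faster than it attacks the aldehyde) from the α face, the β face being blocked by the axial C19 and C20 methyls and the 8β-methyl, and the silyloxy epoxide opens with 1,4-silyl shift to the 6α-silyloxy 7-ketone.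

Step 9
Reactants: 13 7-oxo-6α-(triisopropylsilyloxy)-12,13,14,15,16-pentanorlabdan-11-al
Product: 15 7-oxo-6α-(triisopropylsilyloxy)-13,14,15,16-tetranorlabdan-12-al, via methyl enol ether 14 (not isolated)
Conditions: Ph3P(CH2OMe)Cl, KHMDS, THF, 0 °C → rt; then 2 M HCl, THF, rt
Reagents that add atoms: (methoxymethyl)triphenylphosphonium chloride, COC[P+](c1ccccc1)(c1ccccc1)c1ccccc1.[Cl-]; water, O
Why: Wittig reaction of the aldehyde with the methoxymethylene ylide (the flanked C7 ketone should not compete) followed by acid hydrolysis of the enol ether gives the one-carbon homologue, and the triisopropylsilyl ether survives dilute acid.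

Step 10
Reactants: 15 7-oxo-6α-(triisopropylsilyloxy)-13,14,15,16-tetranorlabdan-12-al
Product: 16 (12E)-7-oxo-6α-(triisopropylsilyloxy)-15-norlabd-12-en-14-al
Conditions: Ph3P=C(CH3)CHO, toluene, 80 °C
Reagents that add atoms: 2-(triphenylphosphoranylidene)propanal, CC(C=O)=P(c1ccccc1)(c1ccccc1)c1ccccc1
Why: The formyl-stabilised Wittig reagent reacts only with the aldehyde and should give the (E)-trisubstituted C12=C13 enal under thermodynamic control.

Step 11
Reactants: 16 (12E)-7-oxo-6α-(triisopropylsilyloxy)-15-norlabd-12-en-14-al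
Product: 17 (12E)-6α-(triisopropylsilyloxy)labda-12,14-dien-7-one (8β-CH3)
Conditions: Ph3PCH3Br, KHMDS, THF, −78 → 0 °C
Reagents that add atoms: methyltriphenylphosphonium bromide, C[P+](c1ccccc1)(c1ccccc1)c1ccccc1.[Br-]
Why: Wittig methylenation of the unhindered enal carbonyl at low temperature should outrun attack on the flanked C7 ketone and completes the (12E)-1,3-diene.

Step 12
Reactants: 17 (12E)-6α-(triisopropylsilyloxy)labda-12,14-dien-7-one
Product: 19 (12E)-8α-hydroxy-6α-(triisopropylsilyloxy)labda-12,14-dien-7-one, via potassium C7–C8 enolate 18 (not isolated)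
Conditions: KHMDS, THF, −78 → −40 °C; then 2-(phenylsulfonyl)-3-phenyloxaziridine, −78 °C; AcOH quench
Reagents that add atoms: 2-(phenylsulfonyl)-3-phenyloxaziridine, O=S(=O)(N1OC1c1ccccc1)c1ccccc1
Why: Enolate oxidation with an N-sulfonyloxaziridine, in which the base should remove H-8 rather than H-6 (H-6 is shielded by the silyloxy group and two syn-axial methyls, and α-silyloxy ketones enolise kinetically away from the oxygen) and oxygen is delivered to the tetrasubstituted enolate from the α face, anti to the axial C20 methyl, which sets 8α-OH/8β-CH3.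

Step 13
Reactants: 19 (12E)-8α-hydroxy-6α-(triisopropylsilyloxy)labda-12,14-dien-7-one
Product: 20 (12E)-6α,8α-dihydroxylabda-12,14-dien-7-one
Conditions: HF·pyridine, pyridine, THF, 0 °C → rt
Reagents that add atoms: none
Why: Fluoride cleaves the activated α-silyloxy ketone Si–O bond under buffered, non-basic conditions, which should avoid α-ketol rearrangement and spare the diene and the tertiary alcohol.

Step 14
Reactants: 20 (12E)-6α,8α-dihydroxylabda-12,14-dien-7-one; 21 angelic acid
Product: 22 (12E)-6α-angeloyloxy-8α-hydroxylabda-12,14-dien-7-one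
Conditions: 21, 2,4,6-trichlorobenzoyl chloride, Et3N, toluene, rt; then 20, 80 °C
Reagents that add atoms: none
Why: Yamaguchi-type esterification through the mixed 2,4,6-trichlorobenzoic anhydride acylates the secondary 6α-hydroxyl (the tertiary 8-hydroxyl is inert) and, run without a nucleophilic amine catalyst, should avoid angelate-to-tiglate isomerisation.

Step 15
Reactants: 22 (12E)-6α-angeloyloxy-8α-hydroxylabda-12,14-dien-7-one
Product: 23 (12E)-6α-angeloyloxylabda-12,14-diene-7β,8α-diol (CNP0189082.1)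
Conditions: NaBH4, CeCl3·7H2O, MeOH/THF, −78 °C
Reagents that add atoms: none
Why: Luche reduction, in which hydride should add to C7 axially from the α face because equatorial attack is blocked by the axial 8β-methyl, giving the equatorial 7β-alcohol, while the low temperature suppresses 6→7 acyl migration and the enoate and diene are not reduced.

Compound list
1 | ethyl acetoacetate | CCOC(=O)CC(C)=O | starting material
2 | ethyl (E)-3-(trifluoromethylsulfonyloxy)but-2-enoate | CCOC(=O)/C=C(\C)OS(=O)(=O)C(F)(F)F | intermediate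
3 | 2,2-dimethylpent-4-enal | C=CCC(C)(C)C=O | starting material
4 | diethyl (2-oxobutyl)phosphonate | CCC(=O)CP(=O)(OCC)OCC | starting material
5 | (E)-6,6-dimethylnona-4,8-dien-3-one | CCC(=O)/C=C/C(C)(C)CC=C | intermediate
6 | (2Z,4E)-6,6-dimethyl-3-(triisopropylsilyloxy)nona-2,4,8-triene | C/C=C(O[Si](C(C)C)(C(C)C)C(C)C)/C=C/C(C)(C)CC=C | intermediate
7 | 9-[(5E,7Z)-4,4-dimethyl-7-(triisopropylsilyloxy)nona-5,7-dien-1-yl]-9-borabicyclo[3.3.1]nonane | C/C=C(O[Si](C(C)C)(C(C)C)C(C)C)/C=C/C(C)(C)CCCB1C2CCCC1CCC2 | intermediate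
8 | ethyl (2E,8E,10Z)-3,7,7-trimethyl-10-(triisopropylsilyloxy)dodeca-2,8,10-trienoate | CCOC(=O)/C=C(\C)CCCC(C)(C)/C=C/C(O[Si](C(C)C)(C(C)C)C(C)C)=C/C | intermediate
9 | (2E,8E,10Z)-3,7,7-trimethyl-10-(triisopropylsilyloxy)dodeca-2,8,10-trien-1-ol | OC/C=C(\C)CCCC(C)(C)/C=C/C(O[Si](C(C)C)(C(C)C)C(C)C)=C/C | intermediate
10 | (2E,8E,10Z)-3,7,7-trimethyl-10-(triisopropylsilyloxy)dodeca-2,8,10-trienal | O=C/C=C(\C)CCCC(C)(C)/C=C/C(O[Si](C(C)C)(C(C)C)C(C)C)=C/C | intermediate
11 | 7-(triisopropylsilyloxy)-12,13,14,15,16-pentanorlabd-6-en-11-al (5α-H, 8β-CH3, 9β-CHO, 10β-CH3) | O=C[C@H]1[C@@H](C)C(O[Si](C(C)C)(C(C)C)C(C)C)=C[C@H]2C(C)(C)CCC[C@@]21C | intermediate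
12 | 6α,7α-epoxy-7β-(triisopropylsilyloxy)-12,13,14,15,16-pentanorlabdan-11-al | O=C[C@H]1[C@@H](C)[C@]3(O[Si](C(C)C)(C(C)C)C(C)C)O[C@@H]3[C@H]2C(C)(C)CCC[C@@]21C | intermediate
13 | 7-oxo-6α-(triisopropylsilyloxy)-12,13,14,15,16-pentanorlabdan-11-al | O=C[C@H]1[C@@H](C)C(=O)[C@H](O[Si](C(C)C)(C(C)C)C(C)C)[C@H]2C(C)(C)CCC[C@@]21C | intermediate
14 | 12-methoxy-6α-(triisopropylsilyloxy)-13,14,15,16-tetranorlabd-11-en-7-one (E/Z mixture) | COC=C[C@H]1[C@@H](C)C(=O)[C@H](O[Si](C(C)C)(C(C)C)C(C)C)[C@H]2C(C)(C)CCC[C@@]21C | intermediate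
15 | 7-oxo-6α-(triisopropylsilyloxy)-13,14,15,16-tetranorlabdan-12-al | O=CC[C@H]1[C@@H](C)C(=O)[C@H](O[Si](C(C)C)(C(C)C)C(C)C)[C@H]2C(C)(C)CCC[C@@]21C | intermediate
16 | (12E)-7-oxo-6α-(triisopropylsilyloxy)-15-norlabd-12-en-14-al | O=C/C(C)=C/C[C@H]1[C@@H](C)C(=O)[C@H](O[Si](C(C)C)(C(C)C)C(C)C)[C@H]2C(C)(C)CCC[C@@]21C | intermediate
17 | (12E)-6α-(triisopropylsilyloxy)labda-12,14-dien-7-one (8β-CH3) | C=C/C(C)=C/C[C@H]1[C@@H](C)C(=O)[C@H](O[Si](C(C)C)(C(C)C)C(C)C)[C@H]2C(C)(C)CCC[C@@]21C | intermediate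
18 | potassium (12E)-6α-(triisopropylsilyloxy)labda-7,12,14-trien-7-olate | C=C/C(C)=C/C[C@H]1C(C)=C([O-])[C@H](O[Si](C(C)C)(C(C)C)C(C)C)[C@H]2C(C)(C)CCC[C@@]21C.[K+] | intermediate
19 | (12E)-8α-hydroxy-6α-(triisopropylsilyloxy)labda-12,14-dien-7-one | C=C/C(C)=C/C[C@H]1[C@](C)(O)C(=O)[C@H](O[Si](C(C)C)(C(C)C)C(C)C)[C@H]2C(C)(C)CCC[C@@]21C | intermediate
20 | (12E)-6α,8α-dihydroxylabda-12,14-dien-7-one | C=C/C(C)=C/C[C@H]1[C@](C)(O)C(=O)[C@H](O)[C@H]2C(C)(C)CCC[C@@]21C | intermediate
21 | angelic acid, (Z)-2-methylbut-2-enoic acid | C/C=C(/C)C(=O)O | starting material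
22 | (12E)-6α-angeloyloxy-8α-hydroxylabda-12,14-dien-7-one | C=C/C(C)=C/C[C@H]1[C@](C)(O)C(=O)[C@H](OC(=O)/C(C)=C\C)[C@H]2C(C)(C)CCC[C@@]21C | intermediate
23 | (12E)-6α-angeloyloxylabda-12,14-diene-7β,8α-diol (CNP0189082.1) | C=C/C(C)=C/C[C@H]1[C@](C)(O)[C@@H](O)[C@H](OC(=O)/C(C)=C\C)[C@H]2C(C)(C)CCC[C@@]21C | target

Total step count: 15. Longest linear sequence: 14 steps (steps 2–15, from 3); step 1 is a one-step branch.

Steps most likely to fail

Step 7. The β,β-disubstituted enal may be activated too weakly, endo and facial selectivity may erode, or the acidic catalyst may protodesilylate the dienol ether. The fallback is an auxiliary-controlled cycloaddition that sets out from 8. Me3SnOH (1,2-dichloroethane, 70 °C) cleaves the ethyl ester to the trienoic acid F1. Pivaloyl chloride/Et3N, then LiCl and (S)-4-benzyloxazolidin-2-one, give the N-acyl oxazolidinone F2. Me2AlCl (CH2Cl2, −30 °C) chelates the s-cis imide, and the diene adds endo, anti to the benzyl group on the C9 Si face, to give the cycloadduct imide F3. LiBH4 (Et2O, a little water) removes the auxiliary and gives the primary alcohol F4, and Dess–Martin periodinane returns the route to 11.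

Step 12. Deprotonation may occur at C6 instead of C8, or the hindered C8 methine may not be deprotonated, so that oxygen is transferred to the wrong carbon or not at all. The fallback reverses the order of the two α-oxygenations and sets out from 11. Methoxymethylene Wittig reaction followed by aqueous HCl hydrolyses both enol ethers to the keto aldehyde F5. Ph3P=C(CH3)CHO gives the enal F6 and Ph3P=CH2 gives the diene ketone F7. KOt-Bu, O2 and P(OEt)3 (THF/t-BuOH, −20 °C) hydroxylate the more substituted, thermodynamic enolate from the α face to the 8α-hydroxy ketone F8. C6 is then the only enolisable position, so LDA (2.2 equiv) and 2-(phenylsulfonyl)-3-phenyloxaziridine install the 6α-hydroxyl from the open α face and the route is rejoined at 20.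

Step 15. The angelate may migrate from O6 to the new O7 alkoxide, and hydride addition may not be fully face-selective. The fallback reduces before acylation and sets out from 19. Me4NBH(OAc)3 (MeCN/AcOH), with hydride delivered from the 8α-hydroxyl, gives the 7β,8α-diol F9. 2-Methoxypropene/PPTS gives the acetonide F10, TBAF frees the 6α-alcohol F11, and the esterification of step 14 gives the angelate acetonide F12. 80% aqueous AcOH at rt removes the acetal and arrives at 23.

Further compounds
F1 | step 7 | (2E,8E,10Z)-3,7,7-trimethyl-10-(triisopropylsilyloxy)dodeca-2,8,10-trienoic acid | OC(=O)/C=C(\C)CCCC(C)(C)/C=C/C(O[Si](C(C)C)(C(C)C)C(C)C)=C/C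
F2 | step 7 | (S)-4-benzyl-3-[(2E,8E,10Z)-3,7,7-trimethyl-10-(triisopropylsilyloxy)dodeca-2,8,10-trienoyl]oxazolidin-2-one | O=C(/C=C(\C)CCCC(C)(C)/C=C/C(O[Si](C(C)C)(C(C)C)C(C)C)=C/C)N1C(=O)OC[C@@H]1Cc1ccccc1
F3 | step 7 | (S)-4-benzyl-3-[7-(triisopropylsilyloxy)-12,13,14,15,16-pentanorlabd-6-en-11-oyl]oxazolidin-2-one | O=C([C@H]1[C@@H](C)C(O[Si](C(C)C)(C(C)C)C(C)C)=C[C@H]2C(C)(C)CCC[C@@]21C)N1C(=O)OC[C@@H]1Cc1ccccc1
F4 | step 7 | 7-(triisopropylsilyloxy)-12,13,14,15,16-pentanorlabd-6-en-11-ol | OC[C@H]1[C@@H](C)C(O[Si](C(C)C)(C(C)C)C(C)C)=C[C@H]2C(C)(C)CCC[C@@]21C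
F5 | step 12 | 7-oxo-13,14,15,16-tetranorlabdan-12-al | O=CC[C@H]1[C@@H](C)C(=O)C[C@H]2C(C)(C)CCC[C@@]21C
F6 | step 12 | (12E)-7-oxo-15-norlabd-12-en-14-al | O=C/C(C)=C/C[C@H]1[C@@H](C)C(=O)C[C@H]2C(C)(C)CCC[C@@]21C
F7 | step 12 | (12E)-labda-12,14-dien-7-one | C=C/C(C)=C/C[C@H]1[C@@H](C)C(=O)C[C@H]2C(C)(C)CCC[C@@]21C
F8 | step 12 | (12E)-8α-hydroxylabda-12,14-dien-7-one | C=C/C(C)=C/C[C@H]1[C@](C)(O)C(=O)C[C@H]2C(C)(C)CCC[C@@]21C
F9 | step 15 | (12E)-6α-(triisopropylsilyloxy)labda-12,14-diene-7β,8α-diol | C=C/C(C)=C/C[C@H]1[C@](C)(O)[C@@H](O)[C@H](O[Si](C(C)C)(C(C)C)C(C)C)[C@H]2C(C)(C)CCC[C@@]21C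
F10 | step 15 | (12E)-7β,8α-(isopropylidenedioxy)-6α-(triisopropylsilyloxy)labda-12,14-diene | C=C/C(C)=C/C[C@H]1[C@]3(C)OC(C)(C)O[C@H]3[C@H](O[Si](C(C)C)(C(C)C)C(C)C)[C@H]2C(C)(C)CCC[C@@]21C
F11 | step 15 | (12E)-7β,8α-(isopropylidenedioxy)labda-12,14-dien-6α-ol | C=C/C(C)=C/C[C@H]1[C@]3(C)OC(C)(C)O[C@H]3[C@H](O)[C@H]2C(C)(C)CCC[C@@]21C
F12 | step 15 | (12E)-6α-angeloyloxy-7β,8α-(isopropylidenedioxy)labda-12,14-diene | C=C/C(C)=C/C[C@H]1[C@]3(C)OC(C)(C)O[C@H]3[C@H](OC(=O)/C(C)=C\C)[C@H]2C(C)(C)CCC[C@@]21C
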